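**Retrosynthetic overview**

1. The route rests on the butenolide ring O1–C2(=O)–C3(OH)=C4(Ph)–C5(CO2Me)(CH2Ar). It maps onto a ketone C=O (C5 and O1), an alkyne (C4 bearing phenyl, C3) and one CO (C2), with the C3 hydroxyl carried as a C3–B bond.
2. Target 15 ⇐ oxidation of the C3–B bond of boryl butenolide 13.
3. 13 ⇐ carbonylative [2+2+1] (hetero-Pauson–Khand) union of arylpyruvate 7, alkynyl boronate 11 and CO 12. This forms C4–C5, C2–C3 and C2–O1, closes the only ring made in the route and sets C5.
4. 7 ⇐ Erlenmeyer azlactone 4 from chroman aldehyde 1 (chroman ring bought intact) and N-acetylglycine 2, then hydrolysis and O-methylation; 11 ⇐ phenylacetylene 8 and a pinacol borate.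

Key step: step 5

**Remarks on the chemistry**

- Aldehyde 1 is taken as a purchasable building block.
- Acid 6 and ester 7 should exist largely as their Z-enol tautomers. They are named and drawn as the keto forms, which is the form that reacts in step 5.
- Step 5 is a 1:1:1 addition of 7, 11 and CO 12 in which every atom of the three components is retained in 13. In practice 11 would be charged in about twofold excess over 7 to allow for its loss by oligomerisation or protodeborylation, and the unreacted remainder would be removed by chromatography.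
- The sense of induction of the ligand in step 5 cannot be predicted. The ligand enantiomer that gives the (R)-product would be chosen from the outcome of a first run.

**Route**

Step 1
Reactants: 1 2,2-dimethylchroman-6-carbaldehyde; 2 N-acetylglycine
Product: 4 (Z)-4-[(2,2-dimethylchroman-6-yl)methylene]-2-methyloxazol-5(4H)-one, via 2-methyloxazol-5(4H)-one 3 (not isolated)
Conditions: Ac2O, NaOAc, 100 °C
Reagents that add atoms: none
Why: Erlenmeyer–Plöchl azlactone synthesis: Ac2O cyclodehydrates 2 to oxazolone 3, whose acidic C4 methylene condenses with the non-enolisable aryl aldehyde 1 to the thermodynamically preferred Z-alkylidene azlactone, a geometry that is lost again in step 2.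

Step 2
Reactants: 4 (Z)-4-[(2,2-dimethylchroman-6-yl)methylene]-2-methyloxazol-5(4H)-one
Product: 6 3-(2,2-dimethylchroman-6-yl)-2-oxopropanoic acid, via (Z)-acetamidoacrylic acid 5 (not isolated)
Conditions: 3 M aq HCl, 1,4-dioxane, reflux
Reagents that add atoms: water (O)
Why: Acid hydrolysis of an azlactone: water opens the lactone to enamide acid 5 and the protonated enamide is hydrolysed to the alpha-keto acid, while the aryl tertiary-alkyl ether of the chroman should persist because its acid-induced opening is reversible in favour of the six-membered ring.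

Step 3
Reactants: 6 3-(2,2-dimethylchroman-6-yl)-2-oxopropanoic acid
Product: 7 methyl 3-(2,2-dimethylchroman-6-yl)-2-oxopropanoate
Conditions: MeI (1.1 equiv), DBU (1.0 equiv), DMF, 0 °C
Reagents that add atoms: iodomethane (CI)
Why: SN2 O-alkylation of the carboxylate: one equivalent of DBU deprotonates only the carboxylic acid, which is far more acidic than the enol, so iodomethane should give the methyl ester without the ketal or enol ether formation that acid-catalysed esterification in methanol would risk.

Step 4
Reactants: 8 phenylacetylene
Product: 11 4,4,5,5-tetramethyl-2-(phenylethynyl)-1,3,2-dioxaborolane, via lithium phenylacetylide 9 (not isolated), via lithium alkynyl(isopropoxy)borate 10 (not isolated)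
Conditions: n-BuLi, THF, −78 °C; 2-isopropoxy-4,4,5,5-tetramethyl-1,3,2-dioxaborolane, −78 °C; HCl in Et2O, −78 °C to rt; filtration, distillation
Reagents that add atoms: 2-isopropoxy-4,4,5,5-tetramethyl-1,3,2-dioxaborolane (CC(C)OB1OC(C)(C)C(C)(C)O1)
Why: Borylation of a lithium acetylide: deprotonated 8 adds to the borate ester to give ate complex 10, and anhydrous HCl removes isopropoxide as propan-2-ol, so that the moisture-sensitive alkynyl boronate is freed and isolated without contact with water.

Step 5
Reactants: 7 methyl 3-(2,2-dimethylchroman-6-yl)-2-oxopropanoate; 11 4,4,5,5-tetramethyl-2-(phenylethynyl)-1,3,2-dioxaborolane; 12 carbon monoxide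
Product: 13 methyl (R)-2-[(2,2-dimethylchroman-6-yl)methyl]-5-oxo-3-phenyl-4-(4,4,5,5-tetramethyl-1,3,2-dioxaborolan-2-yl)-2,5-dihydrofuran-2-carboxylate
Conditions: Ru3(CO)12 (5 mol %), DIFLUORPHOS (15 mol %, using the enantiomer that gives (R)-13), CO (5 atm), toluene, 140 °C, autoclave
Reagents that add atoms: none
Why: Proposed new method: zerovalent ruthenium carrying the chiral bisphosphine binds the keto tautomer of 7 through its ketone and ester oxygens, couples the ketone C=O oxidatively to alkyne 11 to give an oxaruthenacyclopentene (C4–C5 bond, quaternary C5, boron-bearing C3 on ruthenium), inserts CO 12 into the Ru–C3 bond (C2–C3) and closes the lactone by acyl–alkoxide reductive elimination (C2–O1), which returns zerovalent ruthenium. The closest known reaction type is the racemic Ru3(CO)12-catalysed carbonylative [2+2+1] coupling (hetero-Pauson–Khand reaction) of alpha-keto esters and other chelating ketones with alkenes or alkynes and CO to give lactones; a boryl alkyne and asymmetric induction have not been shown for it. The butenolide, the only ring formed, closes in the [2+2+1] mode, its last bond being C2–O1 by reductive elimination from a six-membered acyl(alkoxy)ruthenacycle. The C5 stereocentre arises in the oxidative cyclisation and is controlled by the catalyst alone: the C2-symmetric ligand must shield one face of the planar, chelated 1,2-dicarbonyl unit so that the alkyne reaches the ketone carbon from the other face. The step needs C–C bond formation at the phenyl-bearing alkyne carbon, which the bulk of the pinacolboryl group and the general preference of boryl and silyl alkynes to place the heteroatom-bearing carbon on the metal should secure, and it needs reaction at the ketone instead of the ester, which the higher electrophilicity of the ketone within the chelate secures. Because 7 rests as its enol, the reaction temperature serves to keep the keto tautomer available, and charging the alkyne in excess over the keto ester allows for its loss by oligomerisation or protodeborylation.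

Step 6
Reactants: 13 methyl (R)-2-[(2,2-dimethylchroman-6-yl)methyl]-5-oxo-3-phenyl-4-(4,4,5,5-tetramethyl-1,3,2-dioxaborolan-2-yl)-2,5-dihydrofuran-2-carboxylate
Product: 15 methyl (R)-2-[(2,2-dimethylchroman-6-yl)methyl]-4-hydroxy-5-oxo-3-phenyl-2,5-dihydrofuran-2-carboxylate (4'-dehydroxy aspernolide A), via enol pinacol borate 14 (not isolated)
Conditions: NaBO3·4H2O (2 equiv), THF/H2O 1:1, 0 °C to rt; work-up at pH 3
Reagents that add atoms: sodium perborate ([Na+].[O-]OB=O)
Why: Oxidation of an alkenyl boronate: hydroperoxide from the perborate adds to boron, C3 migrates from boron to oxygen and hydrolysis of borate 14 frees the enol, which is the stable tautomer of the 3-oxo lactone because it is conjugated to the C4 phenyl group, while the quaternary C5 centre is not touched.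

**Compound list**

1 | 2,2-dimethylchroman-6-carbaldehyde | CC1(C)CCc2cc(C=O)ccc2O1 | starting material
2 | N-acetylglycine | CC(=O)NCC(=O)O | starting material
3 | 2-methyloxazol-5(4H)-one | CC1=NCC(=O)O1 | intermediate
4 | (Z)-4-[(2,2-dimethylchroman-6-yl)methylene]-2-methyloxazol-5(4H)-one | CC1=N/C(=C\c2ccc3c(c2)CCC(C)(C)O3)C(=O)O1 | intermediate
5 | (Z)-2-acetamido-3-(2,2-dimethylchroman-6-yl)acrylic acid | CC(=O)N/C(=C\c1ccc2c(c1)CCC(C)(C)O2)C(=O)O | intermediate
6 | 3-(2,2-dimethylchroman-6-yl)-2-oxopropanoic acid | OC(=O)C(=O)Cc1ccc2c(c1)CCC(C)(C)O2 | intermediate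
7 | methyl 3-(2,2-dimethylchroman-6-yl)-2-oxopropanoate | COC(=O)C(=O)Cc1ccc2c(c1)CCC(C)(C)O2 | intermediate
8 | phenylacetylene | C#Cc1ccccc1 | starting material
9 | lithium phenylacetylide | [Li+].[C-]#Cc1ccccc1 | intermediate
10 | lithium isopropoxy(phenylethynyl)(pinacolato)borate | [Li+].CC(C)O[B-]1(C#Cc2ccccc2)OC(C)(C)C(C)(C)O1 | intermediate
11 | 4,4,5,5-tetramethyl-2-(phenylethynyl)-1,3,2-dioxaborolane | CC1(C)OB(C#Cc2ccccc2)OC1(C)C | intermediate
12 | carbon monoxide | [C-]#[O+] | starting material
13 | methyl (R)-2-[(2,2-dimethylchroman-6-yl)methyl]-5-oxo-3-phenyl-4-(4,4,5,5-tetramethyl-1,3,2-dioxaborolan-2-yl)-2,5-dihydrofuran-2-carboxylate | COC(=O)[C@]1(Cc2ccc3c(c2)CCC(C)(C)O3)OC(=O)C(B2OC(C)(C)C(C)(C)O2)=C1c1ccccc1 | intermediate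
14 | methyl (R)-2-[(2,2-dimethylchroman-6-yl)methyl]-5-oxo-3-phenyl-4-[(4,4,5,5-tetramethyl-1,3,2-dioxaborolan-2-yl)oxy]-2,5-dihydrofuran-2-carboxylate | COC(=O)[C@]1(Cc2ccc3c(c2)CCC(C)(C)O3)OC(=O)C(OB2OC(C)(C)C(C)(C)O2)=C1c1ccccc1 | intermediate
15 | methyl (R)-2-[(2,2-dimethylchroman-6-yl)methyl]-4-hydroxy-5-oxo-3-phenyl-2,5-dihydrofuran-2-carboxylate (4'-dehydroxy aspernolide A) | COC(=O)[C@]1(Cc2ccc3c(c2)CCC(C)(C)O3)OC(=O)C(O)=C1c1ccccc1 | target

**Step count**

Total: 6 steps (steps 1–3 and step 4 converge in step 5). Longest linear sequence: 5 steps (1, 2, 3, 5, 6).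

**Steps most likely to fail**

Step 5 (proposed new method). Several processes may defeat it:
- oligomerisation or cyclotrimerisation of the alkyne on ruthenium carbonyl;
- protolytic cleavage of the alkynyl or alkenyl C–B bond by the enol O–H of 7;
- oxidative cyclisation with the reverse regiochemistry;
- self-aldol condensation of 7;
- poor facial selectivity, in particular through a racemic pathway on ligand-free ruthenium carbonyl species at the reaction temperature.

The fallback uses known chemistry, sets out from 7 and returns at 15. Compound 7 would be added slowly to an excess of purchased methyl 2-oxo-3-phenylpropanoate and DBU in DMF at 0 °C. The phenylpyruvate enolate should add to the ketone of 7 to give the aldol adduct dimethyl 2-[(2,2-dimethylchroman-6-yl)methyl]-2-hydroxy-4-oxo-3-phenylpentanedioate F1. Its tertiary alkoxide lactonises onto the terminal ester with loss of methanol and enolises to racemic methyl 2-[(2,2-dimethylchroman-6-yl)methyl]-4-hydroxy-5-oxo-3-phenyl-2,5-dihydrofuran-2-carboxylate F2. After chromatographic removal of the homo-aldol lactones and the reverse cross product, preparative HPLC on a chiral stationary phase would separate 15 from methyl (S)-2-[(2,2-dimethylchroman-6-yl)methyl]-4-hydroxy-5-oxo-3-phenyl-2,5-dihydrofuran-2-carboxylate F3.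

Step 6. Peroxide may over-oxidise the product through cleavage of its 2,3-dioxo tautomer. The basic aqueous medium may saponify the methyl ester or open the lactone. Protodeborylation may compete with oxidation. The fallback sets out from 13 and returns at 15. A Chan–Lam-type C–O coupling with Cu(OAc)2 (Et3N, 4 Å molecular sieves, MeCN, air, rt) should give the enol acetate methyl (R)-4-acetoxy-2-[(2,2-dimethylchroman-6-yl)methyl]-5-oxo-3-phenyl-2,5-dihydrofuran-2-carboxylate F4 without peroxide or aqueous base. K2CO3 in MeOH at 0 °C would then transfer the acetyl group to methanol and give 15; the methyl ester is degenerate toward methanolysis.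

Step 2. Prolonged heating in mineral acid may open the chroman ether, degrade the arylpyruvic acid by decarboxylation or air oxidation, or stop at the enamide. The fallback sets out from 1 and returns at 7. Horner–Wadsworth–Emmons olefination of 1 with methyl 2-[(tert-butyldimethylsilyl)oxy]-2-(dimethoxyphosphoryl)acetate (LiN(SiMe3)2, THF, −78 °C to rt) should give the silyl enol ether methyl 2-[(tert-butyldimethylsilyl)oxy]-3-(2,2-dimethylchroman-6-yl)acrylate F5 as an E/Z mixture. Desilylation with Et3N·3HF in THF at rt would release 7 directly, with no free arylpyruvic acid and no hot acid on the way.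

**Further compounds**

F1 | step 5 | dimethyl 2-[(2,2-dimethylchroman-6-yl)methyl]-2-hydroxy-4-oxo-3-phenylpentanedioate (mixture of stereoisomers) | COC(=O)C(=O)C(c1ccccc1)C(O)(Cc1ccc2c(c1)CCC(C)(C)O2)C(=O)OC
F2 | step 5 | racemic methyl 2-[(2,2-dimethylchroman-6-yl)methyl]-4-hydroxy-5-oxo-3-phenyl-2,5-dihydrofuran-2-carboxylate | COC(=O)C1(Cc2ccc3c(c2)CCC(C)(C)O3)OC(=O)C(O)=C1c1ccccc1
F3 | step 5 | methyl (S)-2-[(2,2-dimethylchroman-6-yl)methyl]-4-hydroxy-5-oxo-3-phenyl-2,5-dihydrofuran-2-carboxylate | COC(=O)[C@@]1(Cc2ccc3c(c2)CCC(C)(C)O3)OC(=O)C(O)=C1c1ccccc1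
F4 | step 6 | methyl (R)-4-acetoxy-2-[(2,2-dimethylchroman-6-yl)methyl]-5-oxo-3-phenyl-2,5-dihydrofuran-2-carboxylate | COC(=O)[C@]1(Cc2ccc3c(c2)CCC(C)(C)O3)OC(=O)C(OC(C)=O)=C1c1ccccc1
F5 | step 2 | methyl 2-[(tert-butyldimethylsilyl)oxy]-3-(2,2-dimethylchroman-6-yl)acrylate (E/Z mixture) | COC(=O)C(O[Si](C)(C)C(C)(C)C)=Cc1ccc2c(c1)CCC(C)(C)O2
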